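**Assumptions.** The SMILES has no stereodescriptor and the molecule has no stereocentre. Each biaryl axis is flanked only by one OH and a peri or ortho C–H, so both rotate at room temperature; the target is treated as one achiral compound and no stereocontrol is needed. 8-Methoxynaphthalen-1-ol and 8-methoxy-1-tetralone are taken as catalogue compounds.

**Retrosynthetic overview**
1. Target ⇐ acid cleavage of two silyl ethers and one MOM ether from a fully aromatic, protected ternaphthalene.
2. Outer naphthols (rings A and C) ⇐ DDQ dehydrogenation of two 2-aryl-1-silyloxy-3,4-dihydronaphthalenes; each outer naphthol is carried as a tetralone enol ether.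
3. Both biaryl bonds (ring A C2–ring B C2 and ring C C2–ring B C4) ⇐ one two-fold palladium-catalysed ketone α-arylation of 8-methoxy-1-tetralone with a 2,4-dibromonaphthalene, in place of a biaryl cross-coupling.
4. Dibromide ⇐ 8-methoxy-1-naphthol by ortho/para dibromination and MOM protection.
5. Ring order: no ring is built from acyclic material; ring B is bought aromatic, rings A and C arrive as tetralones and are aromatised in the penultimate step.

**Route**

Step 1
Reactants: 1 8-methoxynaphthalen-1-ol; 2 N-bromosuccinimide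
Product: 3 2,4-dibromo-8-methoxynaphthalen-1-ol
Conditions: NBS (2.05 equiv), i-Pr2NH (10 mol%), CH2Cl2, 0 °C to rt, dark
Reagents that add atoms: N-bromosuccinimide (2), O=C1CCC(=O)N1Br
Why: Electrophilic aromatic bromination in which the free naphthol OH, the strongest donor, directs bromine to its ortho (C2) and para (C4) positions, the amine-catalysed NBS protocol favouring the OH-bearing ring while the anisole ring is not attacked in CH2Cl2 and its C5 is peri-shielded once C4 is brominated.

Step 2
Reactants: 3 2,4-dibromo-8-methoxynaphthalen-1-ol; 4 chloromethyl methyl ether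
Product: 5 2,4-dibromo-8-methoxy-1-(methoxymethoxy)naphthalene
Conditions: NaH (1.3 equiv), DMF, 0 °C; MOMCl (1.4 equiv), 0 °C to rt
Reagents that add atoms: chloromethyl methyl ether (4), COCCl
Why: Williamson-type O-alkylation of the sodium naphtholate; the base-stable MOM acetal keeps the bromide from entering the palladium step as an electron-rich naphtholate and prevents cyclodehydration of a free ortho-OH onto the ketone introduced next (benzofuran formation).

Step 3
Reactants: 5 2,4-dibromo-8-methoxy-1-(methoxymethoxy)naphthalene; 6 8-methoxy-3,4-dihydronaphthalen-1(2H)-one (8-methoxy-1-tetralone, 2.6 equiv); 7 triethylsilyl trifluoromethanesulfonate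
Product: 9 2,2'-[8-methoxy-1-(methoxymethoxy)naphthalene-2,4-diyl]bis[8-methoxy-1-(triethylsilyloxy)-3,4-dihydronaphthalene], via disodium bis-enolate 8 (not isolated)
Conditions: Pd(OAc)2 (6 mol%), P(t-Bu)3·HBF4 (12 mol%), NaOt-Bu (5.5 equiv), PhMe, 80 °C; then 0 °C, Et3N, TESOTf (excess)
Reagents that add atoms: 8-methoxy-1-tetralone (6), COc1cccc2CCCC(=O)c12; triethylsilyl trifluoromethanesulfonate (7), CC[Si](CC)(CC)OS(=O)(=O)C(F)(F)F
Why: Two-fold Buchwald–Hartwig–Miura ketone α-arylation, in which each C–Br bond adds oxidatively to zerovalent palladium, the sodium enolate of 6 (only one enolisable carbon, so C2 is the only site) replaces bromide and C–C reductive elimination follows; the more acidic α-aryl ketone is deprotonated at once by excess alkoxide, so it rests as the planar bis-enolate 8 (no stereocentre persists, no second arylation at the same carbon) and is capped on oxygen by the silyl triflate.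

Step 4
Reactants: 9 2,2'-[8-methoxy-1-(methoxymethoxy)naphthalene-2,4-diyl]bis[8-methoxy-1-(triethylsilyloxy)-3,4-dihydronaphthalene]
Product: 10 1,1''-bis(triethylsilyloxy)-8,8',8''-trimethoxy-1'-(methoxymethoxy)-2,2':4',2''-ternaphthalene
Conditions: DDQ (2.5 equiv), 2,4,6-collidine (3 equiv), PhMe, 0 °C to rt
Reagents that add atoms: none
Why: Quinone dehydrogenation of 1-silyloxy-3,4-dihydronaphthalenes, in which DDQ abstracts hydride from the allylic C3–H to give a silyloxy- and aryl-stabilised allyl cation that loses the C4 proton, driven by aromatisation of rings A and C; the central ring B has no abstractable hydride and collidine buffers the acidic hydroquinone so the silyl groups stay on.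

Step 5
Reactants: 10 1,1''-bis(triethylsilyloxy)-8,8',8''-trimethoxy-1'-(methoxymethoxy)-2,2':4',2''-ternaphthalene
Product: 11 8,8',8''-trimethoxy-[2,2':4',2''-ternaphthalene]-1,1',1''-triol (CNP0482979.0)
Conditions: HCl (2 M in MeOH), THF, 40 °C, argon, degassed solvents
Reagents that add atoms: none
Why: Acid-catalysed methanolysis of the two aryl silyl ethers and of the MOM acetal in one operation, the aryl methyl ethers being inert to dilute HCl and no ketone being left for the freed central OH to condense with.

**Compound list**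
1 | 8-methoxynaphthalen-1-ol | COc1cccc2cccc(O)c12 | starting material
2 | N-bromosuccinimide | O=C1CCC(=O)N1Br | starting material
3 | 2,4-dibromo-8-methoxynaphthalen-1-ol | COc1cccc2c(Br)cc(Br)c(O)c12 | intermediate
4 | chloromethyl methyl ether | COCCl | starting material
5 | 2,4-dibromo-8-methoxy-1-(methoxymethoxy)naphthalene | COCOc1c(Br)cc(Br)c2cccc(OC)c12 | intermediate
6 | 8-methoxy-3,4-dihydronaphthalen-1(2H)-one (8-methoxy-1-tetralone) | COc1cccc2CCCC(=O)c12 | starting material
7 | triethylsilyl trifluoromethanesulfonate | CC[Si](CC)(CC)OS(=O)(=O)C(F)(F)F | starting material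
8 | disodium 2,2'-[8-methoxy-1-(methoxymethoxy)naphthalene-2,4-diyl]bis(8-methoxy-3,4-dihydronaphthalen-1-olate) | [Na+].[Na+].COCOc1c(C2=C([O-])c3c(OC)cccc3CC2)cc(C2=C([O-])c3c(OC)cccc3CC2)c2cccc(OC)c12 | intermediate (not isolated)
9 | 2,2'-[8-methoxy-1-(methoxymethoxy)naphthalene-2,4-diyl]bis[8-methoxy-1-(triethylsilyloxy)-3,4-dihydronaphthalene] | COCOc1c(C2=C(O[Si](CC)(CC)CC)c3c(OC)cccc3CC2)cc(C2=C(O[Si](CC)(CC)CC)c3c(OC)cccc3CC2)c2cccc(OC)c12 | intermediate
10 | 1,1''-bis(triethylsilyloxy)-8,8',8''-trimethoxy-1'-(methoxymethoxy)-2,2':4',2''-ternaphthalene | COCOc1c(-c2ccc3cccc(OC)c3c2O[Si](CC)(CC)CC)cc(-c2ccc3cccc(OC)c3c2O[Si](CC)(CC)CC)c2cccc(OC)c12 | intermediate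
11 | 8,8',8''-trimethoxy-[2,2':4',2''-ternaphthalene]-1,1',1''-triol (no stereocentre) | COc1cccc2ccc(-c3cc(-c4ccc5cccc(OC)c5c4O)c4cccc(OC)c4c3O)c(O)c12 | target

**Step count.** Total: 5 steps. Longest linear sequence: 5 steps (1 → 3 → 5 → 9 → 10 → 11).

**Steps most likely to fail, with fallbacks**

Step 3 (two-fold α-arylation at two hindered C–Br bonds). It may stall after one coupling, or lose bromine by β-hydride elimination from the palladium enolate. The fallback replaces enolate arylation by a two-fold biaryl cross-coupling; it sets out from 1 and 5 and comes back to the route at 11. Compound 1 is MOM-protected (NaH, MOMCl, DMF) to 8-methoxy-1-(methoxymethoxy)naphthalene F1. Directed ortho-lithiation next to the MOM ether (n-BuLi, TMEDA, THF, 0 °C), B(OMe)3 quench and aqueous NH4Cl give [8-methoxy-1-(methoxymethoxy)naphthalen-2-yl]boronic acid F2. Suzuki–Miyaura coupling of F2 (2.6 equiv) with 5 (Pd(OAc)2, SPhos, K3PO4, PhMe/H2O, 90 °C) gives 8,8',8''-trimethoxy-1,1',1''-tris(methoxymethoxy)-2,2':4',2''-ternaphthalene F3. The step 5 conditions (HCl, MeOH/THF) then give 11.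

Step 4 (DDQ aromatisation). The hydroquinone may desilylate the enol ether back to the ketone, or DDQ may form adducts or over-oxidise. The fallback replaces direct dehydrogenation by halogenation and elimination; it sets out from 9 and comes back at 11. NBS (2.1 equiv, THF, −78 °C) brominates each silyl enol ether at its enol carbon to give 2,2'-[8-methoxy-1-(methoxymethoxy)naphthalene-2,4-diyl]bis(2-bromo-8-methoxy-3,4-dihydronaphthalen-1(2H)-one) F4, a diastereomer mixture whose stereocentres are erased next. DBU (PhMe, 60 °C, argon) eliminates HBr twice and the dienones tautomerise to 8,8',8''-trimethoxy-1'-(methoxymethoxy)-[2,2':4',2''-ternaphthalene]-1,1''-diol F5. HCl in MeOH/THF then removes the MOM group to give 11.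

Step 1 (site of the second bromination, C2 against C5 or C7). The fallback places the C2 bromine by ketone chemistry instead of aromatic substitution; it sets out from 6 and comes back at 3. PhNMe3Br3 (2.2 equiv, THF, rt) gives 2,2-dibromo-8-methoxy-3,4-dihydronaphthalen-1(2H)-one F6. DBU (MeCN, rt) eliminates HBr and the dienone tautomerises to 2-bromo-8-methoxynaphthalen-1-ol F7. One equivalent of NBS (CH2Cl2, 0 °C) then brominates para to the OH at C4 to give 3.

**Further compounds**
F1 | step 3 | 8-methoxy-1-(methoxymethoxy)naphthalene | COCOc1cccc2cccc(OC)c12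
F2 | step 3 | [8-methoxy-1-(methoxymethoxy)naphthalen-2-yl]boronic acid | COCOc1c(B(O)O)ccc2cccc(OC)c12
F3 | step 3 | 8,8',8''-trimethoxy-1,1',1''-tris(methoxymethoxy)-2,2':4',2''-ternaphthalene | COCOc1c(-c2ccc3cccc(OC)c3c2OCOC)cc(-c2ccc3cccc(OC)c3c2OCOC)c2cccc(OC)c12
F4 | step 4 | 2,2'-[8-methoxy-1-(methoxymethoxy)naphthalene-2,4-diyl]bis(2-bromo-8-methoxy-3,4-dihydronaphthalen-1(2H)-one), diastereomer mixture | COCOc1c(C2(Br)CCc3cccc(OC)c3C2=O)cc(C2(Br)CCc3cccc(OC)c3C2=O)c2cccc(OC)c12
F5 | step 4 | 8,8',8''-trimethoxy-1'-(methoxymethoxy)-[2,2':4',2''-ternaphthalene]-1,1''-diol | COCOc1c(-c2ccc3cccc(OC)c3c2O)cc(-c2ccc3cccc(OC)c3c2O)c2cccc(OC)c12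
F6 | step 1 | 2,2-dibromo-8-methoxy-3,4-dihydronaphthalen-1(2H)-one | COc1cccc2CCC(Br)(Br)C(=O)c12
F7 | step 1 | 2-bromo-8-methoxynaphthalen-1-ol | COc1cccc2ccc(Br)c(O)c12
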